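**Retrosynthetic overview**

1. The route rests on ring B being a resorcinol: the oxygens on C2' and C4' are 1,3-related, and C1'/C6' can be the two carbons of an ethynyl group on C2 of the pyranone (ring C). Ring B is therefore cut at C1'–C2' and C5'–C6' into a 2-ethynylchromone and 1-methoxy-1,3-bis(trimethylsilyloxy)buta-1,3-diene (from methyl acetoacetate).
2. The alkyne comes from the 2-unsubstituted 3-prenylchromone by C2 zincation, iodination and Sonogashira coupling. Ring C comes from an o-hydroxyaryl 5-methylhex-4-enyl ketone and DMF dimethyl acetal.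
3. Ring A is bought as 5-methoxyresorcinol. Two directed ortho-lithiations place the C6 chain (between OMe and OMOM, with 2-isopropyloxirane) and the acyl group (between OMOM and OSi), so the linear 5,6,7-pattern is fixed before ring C is closed.
4. Order of ring formation: ring A (purchased), ring C (step 9), ring B (step 15). Step 16 removes the MOM ether and the dioxolane.

Key step: step 15

Remark: 5-methoxyresorcinol, racemic 2-isopropyloxirane and N-methoxy-N-methylacetamide are taken as purchasable; alcohol 6 and cycloadduct 27 are racemic, and their stereocentres are destroyed in steps 4 and 15.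

**Route**

Step 1
Reactants: 1 5-methoxyresorcinol
Product: 2 3-methoxy-5-(triisopropylsilyloxy)phenol
Conditions: TIPSCl (0.5 equiv per 1), imidazole, DMF, 0 °C to rt; excess 1 recovered
Reagents that add atoms: triisopropylsilyl chloride, CC(C)[Si](Cl)(C(C)C)C(C)C
Why: Silyl ether formation on one of two equivalent phenols, with the diol in excess and a bulky chloride so that the mono-ether should dominate; the silylated oxygen is the future O1 of the chromone.

Step 2
Reactants: 2 3-methoxy-5-(triisopropylsilyloxy)phenol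
Product: 3 triisopropyl[3-methoxy-5-(methoxymethoxy)phenoxy]silane
Conditions: MOMCl, iPr2NEt, CH2Cl2, 0 °C to rt
Reagents that add atoms: chloromethyl methyl ether, COCCl
Why: O-alkylation of the remaining phenol (MOM protection) installs the acetal that directs both later lithiations and ends as the 5-O protecting group.

Step 3
Reactants: 3 triisopropyl[3-methoxy-5-(methoxymethoxy)phenoxy]silane; 4 2-isopropyloxirane (racemic)
Product: 6 rac-1-[2-methoxy-6-(methoxymethoxy)-4-(triisopropylsilyloxy)phenyl]-3-methylbutan-2-ol, via aryllithium 5 (not isolated)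
Conditions: n-BuLi, THF, 0 °C; then 4, BF3·OEt2, −78 °C
Reagents that add atoms: none
Why: Directed ortho-metalation at the carbon flanked by OMe and OMOM (cooperative directing groups, the bulky OTIPS group does not direct) followed by BF3-promoted SN2 opening of the terminal epoxide at its CH2 carbon should give the C6 side chain as a racemic secondary alcohol whose stereocentre is removed in step 4.

Step 4
Reactants: 6 rac-1-[2-methoxy-6-(methoxymethoxy)-4-(triisopropylsilyloxy)phenyl]-3-methylbutan-2-ol
Product: 7 1-[2-methoxy-6-(methoxymethoxy)-4-(triisopropylsilyloxy)phenyl]-3-methylbutan-2-one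
Conditions: nPr4NRuO4 (cat.), NMO, 4 Å MS, CH2Cl2, rt
Reagents that add atoms: none
Why: Ley–Griffith oxidation of a secondary alcohol to the ketone under neutral conditions that should leave the MOM acetal and the aryl silyl ether untouched.

Step 5
Reactants: 7 1-[2-methoxy-6-(methoxymethoxy)-4-(triisopropylsilyloxy)phenyl]-3-methylbutan-2-one
Product: 8 2-isopropyl-2-[2-methoxy-6-(methoxymethoxy)-4-(triisopropylsilyloxy)benzyl]-1,3-dioxolane
Conditions: TMSOCH2CH2OTMS, TMSOTf (cat.), CH2Cl2, −78 to −20 °C; then pyridine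
Reagents that add atoms: 1,2-bis(trimethylsilyloxy)ethane, C[Si](C)(C)OCCO[Si](C)(C)C
Why: Noyori ketalisation with aprotic TMSOTf catalysis at low temperature should convert the dialkyl ketone into the dioxolane without protic acid, so that the aryl MOM and TIPS ethers persist and the enolisable ketone is masked against the bases used later.

Step 6
Reactants: 8 2-isopropyl-2-[2-methoxy-6-(methoxymethoxy)-4-(triisopropylsilyloxy)benzyl]-1,3-dioxolane; 9 N-methoxy-N-methylacetamide
Product: 11 1-{4-methoxy-2-(methoxymethoxy)-3-[(2-isopropyl-1,3-dioxolan-2-yl)methyl]-6-(triisopropylsilyloxy)phenyl}ethanone, via aryllithium 10 (not isolated)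
Conditions: s-BuLi, TMEDA, THF, −78 °C; then 9, −78 to 0 °C
Reagents that add atoms: none
Why: A second directed ortho-metalation, now directed by the MOM group to the only C–H next to it (between OMOM and OTIPS), followed by acylation with the Weinreb amide, whose chelated tetrahedral adduct prevents over-addition, should give the aryl methyl ketone.

Step 7
Reactants: 11 1-{4-methoxy-2-(methoxymethoxy)-3-[(2-isopropyl-1,3-dioxolan-2-yl)methyl]-6-(triisopropylsilyloxy)phenyl}ethanone; 12 prenyl bromide
Product: 14 1-{4-methoxy-2-(methoxymethoxy)-3-[(2-isopropyl-1,3-dioxolan-2-yl)methyl]-6-(triisopropylsilyloxy)phenyl}-5-methylhex-4-en-1-one, via lithium enolate 13 (not isolated)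
Conditions: LiN(iPr)2, THF, −78 °C; then 12, −78 to 0 °C
Reagents that add atoms: none
Why: The kinetic lithium enolate of the methyl ketone (its only enolisable position) should be alkylated by SN2 reaction with the primary allylic bromide, which builds the carbon chain of the later C3-prenyl group.

Step 8
Reactants: 14 1-{4-methoxy-2-(methoxymethoxy)-3-[(2-isopropyl-1,3-dioxolan-2-yl)methyl]-6-(triisopropylsilyloxy)phenyl}-5-methylhex-4-en-1-one
Product: 15 1-{6-hydroxy-4-methoxy-2-(methoxymethoxy)-3-[(2-isopropyl-1,3-dioxolan-2-yl)methyl]phenyl}-5-methylhex-4-en-1-one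
Conditions: TBAF, AcOH, THF, 0 °C
Reagents that add atoms: none
Why: Fluoride cleavage of the aryl silyl ether should be fast because the ortho-acyl phenoxide is a good leaving group, and the acetic acid buffer keeps the acetals and the ketone untouched.

Step 9
Reactants: 15 1-{6-hydroxy-4-methoxy-2-(methoxymethoxy)-3-[(2-isopropyl-1,3-dioxolan-2-yl)methyl]phenyl}-5-methylhex-4-en-1-one
Product: 17 7-methoxy-5-(methoxymethoxy)-6-[(2-isopropyl-1,3-dioxolan-2-yl)methyl]-3-(3-methylbut-2-enyl)-4H-chromen-4-one, via enaminone 16 (not isolated)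
Conditions: Me2NCH(OMe)2, toluene, 100 °C; then AcOH (cat.), rt
Reagents that add atoms: N,N-dimethylformamide dimethyl acetal, COC(OC)N(C)C
Why: Enaminone formation at the α-methylene followed by intramolecular addition–elimination of the phenol (6-endo-trig, loss of dimethylamine), the standard chromone synthesis, should close ring C with the prenyl group on C3 and C2 unsubstituted.

Step 10
Reactants: 17 7-methoxy-5-(methoxymethoxy)-6-[(2-isopropyl-1,3-dioxolan-2-yl)methyl]-3-(3-methylbut-2-enyl)-4H-chromen-4-one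
Product: 19 2-iodo-7-methoxy-5-(methoxymethoxy)-6-[(2-isopropyl-1,3-dioxolan-2-yl)methyl]-3-(3-methylbut-2-enyl)-4H-chromen-4-one, via chromen-2-ylzinc chloride 18 (not isolated)
Conditions: TMPZnCl·LiCl (TMP = 2,2,6,6-tetramethylpiperidide), THF, 25 °C; then I2, THF, 0 °C; Na2S2O3 work-up
Reagents that add atoms: iodine, [I][I]
Why: Directed zincation with a zinc amide base removes the most acidic C–H of the chromone (C2–H, vinylic and next to O1) without attacking the carbonyl, and iodinolysis of the C–Zn bond should give the 2-iodide.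

Step 11
Reactants: 19 2-iodo-7-methoxy-5-(methoxymethoxy)-6-[(2-isopropyl-1,3-dioxolan-2-yl)methyl]-3-(3-methylbut-2-enyl)-4H-chromen-4-one; 20 trimethylsilylacetylene
Product: 21 7-methoxy-5-(methoxymethoxy)-6-[(2-isopropyl-1,3-dioxolan-2-yl)methyl]-3-(3-methylbut-2-enyl)-2-[(trimethylsilyl)ethynyl]-4H-chromen-4-one
Conditions: Pd(PPh3)2Cl2 (cat.), CuI (cat.), Et3N, THF, rt, degassed
Reagents that add atoms: none
Why: Sonogashira coupling, in which the 2-iodochromone behaves as a β-iodo enone that should add oxidatively to zerovalent palladium with ease.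

Step 12
Reactants: 21 7-methoxy-5-(methoxymethoxy)-6-[(2-isopropyl-1,3-dioxolan-2-yl)methyl]-3-(3-methylbut-2-enyl)-2-[(trimethylsilyl)ethynyl]-4H-chromen-4-one
Product: 22 2-ethynyl-7-methoxy-5-(methoxymethoxy)-6-[(2-isopropyl-1,3-dioxolan-2-yl)methyl]-3-(3-methylbut-2-enyl)-4H-chromen-4-one
Conditions: TBAF, AcOH, THF, −20 to 0 °C; used directly
Reagents that add atoms: none
Why: Fluoride protodesilylation of the C(sp)–Si bond, with an acetic acid buffer so that no alkoxide or acetylide can add to the activated alkyne.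

Step 13
Reactants: 23 methyl acetoacetate
Product: 24 methyl (E)-3-(trimethylsilyloxy)but-2-enoate (E drawn; either enol ether isomer serves)
Conditions: TMSCl, Et3N, hexane, rt
Reagents that add atoms: chlorotrimethylsilane, C[Si](C)(C)Cl
Why: O-silylation of the enol of a β-keto ester (silyl enol ether formation).

Step 14
Reactants: 24 methyl (E)-3-(trimethylsilyloxy)but-2-enoate
Product: 26 (1Z)-1-methoxy-1,3-bis(trimethylsilyloxy)buta-1,3-diene (one ketene acetal geometry drawn), via lithium dienolate 25 (not isolated)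
Conditions: LiN(iPr)2, THF, −78 °C; then TMSCl, −78 °C to rt; distilled
Reagents that add atoms: chlorotrimethylsilane, C[Si](C)(C)Cl
Why: γ-Deprotonation of the vinylogous ester and O-silylation of the dienolate is the standard preparation of this 1-alkoxy-1,3-bis(silyloxy)diene, and the ketene acetal geometry is of no consequence because it is lost on aromatisation.

Step 15
Reactants: 22 2-ethynyl-7-methoxy-5-(methoxymethoxy)-6-[(2-isopropyl-1,3-dioxolan-2-yl)methyl]-3-(3-methylbut-2-enyl)-4H-chromen-4-one; 26 (1Z)-1-methoxy-1,3-bis(trimethylsilyloxy)buta-1,3-diene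
Product: 29 2-(2,4-dihydroxyphenyl)-7-methoxy-5-(methoxymethoxy)-6-[(2-isopropyl-1,3-dioxolan-2-yl)methyl]-3-(3-methylbut-2-enyl)-4H-chromen-4-one, via cycloadduct 27 (not isolated), via bis-silyl ether 28 (not isolated)
Conditions: 26 (3 equiv), toluene, 90 °C, sealed tube; then K2CO3 (cat.), MeOH, rt
Reagents that add atoms: none
Why: Proposed new method: the terminal alkyne carbon of 22 is the δ-terminus of the O=C4–C3=C2–C≡C acceptor, so the nucleophilic CH2 terminus of the electron-rich diene 26 should bond to it and the ketene acetal carbon to the internal alkyne carbon, either in a concerted asynchronous [4+2] cycloaddition or by vinylogous Mukaiyama–Michael addition followed by ring closure. The closest known reaction type is the Diels–Alder benzannulation of 1-alkoxy-1,3-bis(silyloxy)dienes and related Danishefsky- and Brassard-type dienes with alkynones and propiolates, which gives resorcinol derivatives after loss of alcohol; here the activation is relayed through the C2=C3 bond of the chromone, which is why heat and excess diene are planned. Ring B is closed by this intermolecular [4+2] annulation, which forms C1'–C2' and C5'–C6' (a six-membered carbocycle from the two alkyne carbons and the four diene carbons); cycloadduct 27 should then lose methanol by 1,4-elimination across C2'/C5' to give arene 28, and catalytic methanolysis removes both silyl groups. No stereocentre is set: the ketal carbon C2' of 27 is stereogenic only in passing and is racemic. The selectivity needed is regiochemical, 2',4'- and not 3',5'-oxygenation and reaction at the alkyne and not at C2=C3; it is secured by pairing the most nucleophilic diene terminus with the unhindered terminal alkyne carbon, while the tetrasubstituted C2=C3 bond is too hindered to compete. The neutral thermal conditions and the mildly basic methanolysis should leave the MOM ether and the dioxolane in place.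

Step 16
Reactants: 29 2-(2,4-dihydroxyphenyl)-7-methoxy-5-(methoxymethoxy)-6-[(2-isopropyl-1,3-dioxolan-2-yl)methyl]-3-(3-methylbut-2-enyl)-4H-chromen-4-one
Product: 30 2-(2,4-dihydroxyphenyl)-5-hydroxy-7-methoxy-6-(3-methyl-2-oxobutyl)-3-(3-methylbut-2-enyl)-4H-chromen-4-one (target CNP0291994.0)
Conditions: HCl (2 M aq), THF/MeOH, rt to 40 °C
Reagents that add atoms: water, O
Why: Acid-catalysed hydrolysis of the MOM acetal and of the dioxolane in one operation; the freed 5-OH is hydrogen-bonded to the C4 carbonyl, which should disfavour cyclodehydration onto the side-chain ketone, and dilute acid at moderate temperature should leave the prenyl group intact.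

**Compound list**

1 | 5-methoxyresorcinol | COc1cc(O)cc(O)c1 | starting material
2 | 3-methoxy-5-(triisopropylsilyloxy)phenol | COc1cc(O)cc(O[Si](C(C)C)(C(C)C)C(C)C)c1 | intermediate
3 | triisopropyl[3-methoxy-5-(methoxymethoxy)phenoxy]silane | COCOc1cc(OC)cc(O[Si](C(C)C)(C(C)C)C(C)C)c1 | intermediate
4 | 2-isopropyloxirane (racemic) | CC(C)C1CO1 | starting material
5 | [2-methoxy-6-(methoxymethoxy)-4-(triisopropylsilyloxy)phenyl]lithium | [Li]c1c(OC)cc(O[Si](C(C)C)(C(C)C)C(C)C)cc1OCOC | intermediate (not isolated)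
6 | rac-1-[2-methoxy-6-(methoxymethoxy)-4-(triisopropylsilyloxy)phenyl]-3-methylbutan-2-ol | COCOc1cc(O[Si](C(C)C)(C(C)C)C(C)C)cc(OC)c1CC(O)C(C)C | intermediate
7 | 1-[2-methoxy-6-(methoxymethoxy)-4-(triisopropylsilyloxy)phenyl]-3-methylbutan-2-one | COCOc1cc(O[Si](C(C)C)(C(C)C)C(C)C)cc(OC)c1CC(=O)C(C)C | intermediate
8 | 2-isopropyl-2-[2-methoxy-6-(methoxymethoxy)-4-(triisopropylsilyloxy)benzyl]-1,3-dioxolane | COCOc1cc(O[Si](C(C)C)(C(C)C)C(C)C)cc(OC)c1CC1(C(C)C)OCCO1 | intermediate
9 | N-methoxy-N-methylacetamide | CON(C)C(C)=O | starting material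
10 | {4-methoxy-2-(methoxymethoxy)-3-[(2-isopropyl-1,3-dioxolan-2-yl)methyl]-6-(triisopropylsilyloxy)phenyl}lithium | COCOc1c([Li])c(O[Si](C(C)C)(C(C)C)C(C)C)cc(OC)c1CC1(C(C)C)OCCO1 | intermediate (not isolated)
11 | 1-{4-methoxy-2-(methoxymethoxy)-3-[(2-isopropyl-1,3-dioxolan-2-yl)methyl]-6-(triisopropylsilyloxy)phenyl}ethanone | COCOc1c(C(C)=O)c(O[Si](C(C)C)(C(C)C)C(C)C)cc(OC)c1CC1(C(C)C)OCCO1 | intermediate
12 | prenyl bromide (1-bromo-3-methylbut-2-ene) | CC(C)=CCBr | starting material
13 | lithium enolate of 11 | COCOc1c(C(=C)O[Li])c(O[Si](C(C)C)(C(C)C)C(C)C)cc(OC)c1CC1(C(C)C)OCCO1 | intermediate (not isolated)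
14 | 1-{4-methoxy-2-(methoxymethoxy)-3-[(2-isopropyl-1,3-dioxolan-2-yl)methyl]-6-(triisopropylsilyloxy)phenyl}-5-methylhex-4-en-1-one | COCOc1c(C(=O)CCC=C(C)C)c(O[Si](C(C)C)(C(C)C)C(C)C)cc(OC)c1CC1(C(C)C)OCCO1 | intermediate
15 | 1-{6-hydroxy-4-methoxy-2-(methoxymethoxy)-3-[(2-isopropyl-1,3-dioxolan-2-yl)methyl]phenyl}-5-methylhex-4-en-1-one | COCOc1c(C(=O)CCC=C(C)C)c(O)cc(OC)c1CC1(C(C)C)OCCO1 | intermediate
16 | (E)-2-[(dimethylamino)methylidene] derivative of 15 (enaminone; E drawn) | COCOc1c(C(=O)/C(CC=C(C)C)=C/N(C)C)c(O)cc(OC)c1CC1(C(C)C)OCCO1 | intermediate (not isolated)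
17 | 7-methoxy-5-(methoxymethoxy)-6-[(2-isopropyl-1,3-dioxolan-2-yl)methyl]-3-(3-methylbut-2-enyl)-4H-chromen-4-one | COc1cc2occ(CC=C(C)C)c(=O)c2c(OCOC)c1CC1(C(C)C)OCCO1 | intermediate
18 | chromen-2-ylzinc chloride of 17 | COc1cc2oc([Zn]Cl)c(CC=C(C)C)c(=O)c2c(OCOC)c1CC1(C(C)C)OCCO1 | intermediate (not isolated)
19 | 2-iodo-7-methoxy-5-(methoxymethoxy)-6-[(2-isopropyl-1,3-dioxolan-2-yl)methyl]-3-(3-methylbut-2-enyl)-4H-chromen-4-one | COc1cc2oc(I)c(CC=C(C)C)c(=O)c2c(OCOC)c1CC1(C(C)C)OCCO1 | intermediate
20 | trimethylsilylacetylene | C#C[Si](C)(C)C | starting material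
21 | 7-methoxy-5-(methoxymethoxy)-6-[(2-isopropyl-1,3-dioxolan-2-yl)methyl]-3-(3-methylbut-2-enyl)-2-[(trimethylsilyl)ethynyl]-4H-chromen-4-one | COc1cc2oc(C#C[Si](C)(C)C)c(CC=C(C)C)c(=O)c2c(OCOC)c1CC1(C(C)C)OCCO1 | intermediate
22 | 2-ethynyl-7-methoxy-5-(methoxymethoxy)-6-[(2-isopropyl-1,3-dioxolan-2-yl)methyl]-3-(3-methylbut-2-enyl)-4H-chromen-4-one | COc1cc2oc(C#C)c(CC=C(C)C)c(=O)c2c(OCOC)c1CC1(C(C)C)OCCO1 | intermediate
23 | methyl acetoacetate | COC(=O)CC(C)=O | starting material
24 | methyl (E)-3-(trimethylsilyloxy)but-2-enoate | COC(=O)/C=C(\C)O[Si](C)(C)C | intermediate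
25 | lithium dienolate of 24 | CO/C(O[Li])=C/C(=C)O[Si](C)(C)C | intermediate (not isolated)
26 | (1Z)-1-methoxy-1,3-bis(trimethylsilyloxy)buta-1,3-diene | CO/C(O[Si](C)(C)C)=C/C(=C)O[Si](C)(C)C | intermediate
27 | 2-[6-methoxy-4,6-bis(trimethylsilyloxy)cyclohexa-1,4-dien-1-yl]-7-methoxy-5-(methoxymethoxy)-6-[(2-isopropyl-1,3-dioxolan-2-yl)methyl]-3-(3-methylbut-2-enyl)-4H-chromen-4-one (racemic at the ketal carbon) | COc1cc2oc(C3=CCC(O[Si](C)(C)C)=CC3(OC)O[Si](C)(C)C)c(CC=C(C)C)c(=O)c2c(OCOC)c1CC1(C(C)C)OCCO1 | intermediate (not isolated)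
28 | 2-[2,4-bis(trimethylsilyloxy)phenyl]-7-methoxy-5-(methoxymethoxy)-6-[(2-isopropyl-1,3-dioxolan-2-yl)methyl]-3-(3-methylbut-2-enyl)-4H-chromen-4-one | COc1cc2oc(-c3ccc(O[Si](C)(C)C)cc3O[Si](C)(C)C)c(CC=C(C)C)c(=O)c2c(OCOC)c1CC1(C(C)C)OCCO1 | intermediate (not isolated)
29 | 2-(2,4-dihydroxyphenyl)-7-methoxy-5-(methoxymethoxy)-6-[(2-isopropyl-1,3-dioxolan-2-yl)methyl]-3-(3-methylbut-2-enyl)-4H-chromen-4-one | COc1cc2oc(-c3ccc(O)cc3O)c(CC=C(C)C)c(=O)c2c(OCOC)c1CC1(C(C)C)OCCO1 | intermediate
30 | 2-(2,4-dihydroxyphenyl)-5-hydroxy-7-methoxy-6-(3-methyl-2-oxobutyl)-3-(3-methylbut-2-enyl)-4H-chromen-4-one | COc1cc2oc(-c3ccc(O)cc3O)c(CC=C(C)C)c(=O)c2c(O)c1CC(=O)C(C)C | target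

**Step count**

Total steps: 16. Longest linear sequence: 14 (steps 1–12, 15 and 16); the diene branch (steps 13 and 14) joins at step 15.

**Steps most likely to fail, with fallbacks**

First, the ring B cycloaddition (step 15, the proposed new method). The alkyne is activated only through the chromone, so cycloaddition may be slower than thermal silyl migration or decomposition of the diene, or the reaction may stop at an open-chain conjugate adduct that does not close. The fallback uses known cross-coupling and sets out from chromone 17. It is zincated as in step 10 to 18, and this zinc reagent is coupled (Negishi coupling, Pd(OAc)2/SPhos, THF, 50 °C) with 1-bromo-2,4-bis(methoxymethoxy)benzene F1, which is made from commercial 4-bromoresorcinol with MOMCl and iPr2NEt. This should give 2-[2,4-bis(methoxymethoxy)phenyl]-7-methoxy-5-(methoxymethoxy)-6-[(2-isopropyl-1,3-dioxolan-2-yl)methyl]-3-(3-methylbut-2-enyl)-4H-chromen-4-one F2. Under the conditions of step 16, F2 loses its three MOM groups and the dioxolane and comes back to the route at target 30.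

Second, the acylating lithiation (step 6). Deprotonation between OMOM and the bulky silyl ether may be slow or incomplete, the ortho-lithiated aryl silyl ether may undergo O-to-C silyl migration, and the hindered aryllithium may deprotonate the amide instead of adding to it. The fallback replaces the silyl ether by a second acetal directing group and sets out from 8. Fluoride (TBAF, AcOH, THF) should give 3-methoxy-5-(methoxymethoxy)-4-[(2-isopropyl-1,3-dioxolan-2-yl)methyl]phenol F3. SEMCl and iPr2NEt then give [2-({3-methoxy-5-(methoxymethoxy)-4-[(2-isopropyl-1,3-dioxolan-2-yl)methyl]phenoxy}methoxy)ethyl]trimethylsilane F4. Lithiation with n-BuLi (THF, 0 °C) between the two acetal groups and acylation with 9 should give 1-{4-methoxy-2-(methoxymethoxy)-3-[(2-isopropyl-1,3-dioxolan-2-yl)methyl]-6-{[2-(trimethylsilyl)ethoxy]methoxy}phenyl}ethanone F5. Enolate alkylation (LiN(iPr)2, then 12) gives 1-{4-methoxy-2-(methoxymethoxy)-3-[(2-isopropyl-1,3-dioxolan-2-yl)methyl]-6-{[2-(trimethylsilyl)ethoxy]methoxy}phenyl}-5-methylhex-4-en-1-one F6. Fluoride-induced fragmentation of the SEM ether (TBAF, DMPU, THF, 60 °C), which leaves the MOM ether, comes back to the route at phenol ketone 15.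

Third, the epoxide opening (step 3). BF3 may rearrange or oligomerise the branched epoxide, may bind the aryllithium as an unreactive borate, or may attack the MOM acetal, so that the hindered aryllithium is quenched without C–C bond formation. The fallback sets out from 3. After lithiation as in step 3 to 5, copper-catalysed allylation (CuBr·SMe2 cat., then prenyl bromide 12, −78 to 0 °C) should give triisopropyl[3-methoxy-5-(methoxymethoxy)-4-(3-methylbut-2-enyl)phenoxy]silane F7. Hydroboration–oxidation (BH3·SMe2, THF, 0 °C; then NaOH, H2O2) places the hydroxyl on the less substituted alkene carbon and comes back to the route at alcohol 6.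

**Further compounds**

F1 | step 15 | 1-bromo-2,4-bis(methoxymethoxy)benzene | COCOc1ccc(Br)c(OCOC)c1
F2 | step 15 | 2-[2,4-bis(methoxymethoxy)phenyl]-7-methoxy-5-(methoxymethoxy)-6-[(2-isopropyl-1,3-dioxolan-2-yl)methyl]-3-(3-methylbut-2-enyl)-4H-chromen-4-one | COCOc1ccc(-c2oc3cc(OC)c(CC4(C(C)C)OCCO4)c(OCOC)c3c(=O)c2CC=C(C)C)c(OCOC)c1
F3 | step 6 | 3-methoxy-5-(methoxymethoxy)-4-[(2-isopropyl-1,3-dioxolan-2-yl)methyl]phenol | COCOc1cc(O)cc(OC)c1CC1(C(C)C)OCCO1
F4 | step 6 | [2-({3-methoxy-5-(methoxymethoxy)-4-[(2-isopropyl-1,3-dioxolan-2-yl)methyl]phenoxy}methoxy)ethyl]trimethylsilane | COCOc1cc(OCOCC[Si](C)(C)C)cc(OC)c1CC1(C(C)C)OCCO1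
F5 | step 6 | 1-{4-methoxy-2-(methoxymethoxy)-3-[(2-isopropyl-1,3-dioxolan-2-yl)methyl]-6-{[2-(trimethylsilyl)ethoxy]methoxy}phenyl}ethanone | COCOc1c(C(C)=O)c(OCOCC[Si](C)(C)C)cc(OC)c1CC1(C(C)C)OCCO1
F6 | step 6 | 1-{4-methoxy-2-(methoxymethoxy)-3-[(2-isopropyl-1,3-dioxolan-2-yl)methyl]-6-{[2-(trimethylsilyl)ethoxy]methoxy}phenyl}-5-methylhex-4-en-1-one | COCOc1c(C(=O)CCC=C(C)C)c(OCOCC[Si](C)(C)C)cc(OC)c1CC1(C(C)C)OCCO1
F7 | step 3 | triisopropyl[3-methoxy-5-(methoxymethoxy)-4-(3-methylbut-2-enyl)phenoxy]silane | COCOc1cc(O[Si](C(C)C)(C(C)C)C(C)C)cc(OC)c1CC=C(C)C
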